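**Retrosynthetic overview**
1. Target 20 ⇒ global hydrogenolysis of its hexadeca-O-benzyl ether 19.
2. 19 ⇒ cut the diarylmethine–ring B' bond: ring B' arrives as arylzinc 17, and the benzylic carbon is held in a temporary 2-arylchroman 13, which is opened in that step with net retention (double inversion through the neighbouring gallate).
3. 13 ⇒ cut the C8–C(benzylic) bond: octa-O-benzyl-(−)-gallocatechin gallate 11 (from (−)-gallocatechin 9 and acid 3; supplies rings A, B, C and both lower stereocentres) plus lactol 8, joined by a 1,2-trans Friedel–Crafts C-arylation.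
4. 8 ⇒ one-pot amine-catalysed annulation/α-aroyloxylation of the symmetric 3,5-bis(benzyloxy)phenol 2 with acrolein 6 and diaroyl peroxide 5; this breaks the symmetry of the phenol and sets the only stereocentre made from scratch.
5. Ring order: temporary upper pyran ring (step 4) → lower flavan rings taken intact from gallocatechin → temporary ring opened (step 9); the carbinol centre then dictates the diarylmethine centre.

Assumption: (−)-gallocatechin (2S,3R), 3,4,5-tris(benzyloxy)benzoic acid and 5-bromobenzene-1,2,3-triol are bought; the target SMILES is read as lower unit 2S,3R and upper chain 1R (diarylmethine), 2S (carbinol).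

**Step 1**
Reactants: 1 phloroglucinol
Product: 2 3,5-bis(benzyloxy)phenol
Conditions: BnBr (2.0 equiv), K2CO3 (2.2 equiv), DMF, 0 °C to rt; chromatography (mono- and tribenzyl ethers recycled)
Reagents that add atoms: benzyl bromide, BrCc1ccccc1
Why: Williamson etherification, run statistically on the threefold-symmetric triol to give the C2v-symmetric diether; no stereocentre.

**Step 2**
Reactants: 3 3,4,5-tris(benzyloxy)benzoic acid
Product: 4 3,4,5-tris(benzyloxy)peroxybenzoic acid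
Conditions: 1,1'-carbonyldiimidazole (1.1 equiv), THF, rt, 1 h; then 50% aq. H2O2 (6 equiv), 0 °C, 30 min; cold aqueous work-up, titrated iodometrically and used at once
Reagents that add atoms: hydrogen peroxide, OO
Why: Perhydrolysis of the acyl imidazolide (peroxy acid synthesis from an N-acylimidazole), with excess H2O2 keeping the peracid from being acylated a second time; benzyl ethers are inert and no stereocentre is involved.

**Step 3**
Reactants: 4 3,4,5-tris(benzyloxy)peroxybenzoic acid; 3 3,4,5-tris(benzyloxy)benzoic acid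
Product: 5 bis[3,4,5-tris(benzyloxy)benzoyl] peroxide
Conditions: 4 (1.0 equiv), 3 (1.0 equiv), DCC (1.05 equiv), CH2Cl2/Et2O, 0 °C, dark; filtration; precipitation from cold MeOH
Reagents that add atoms: none
Why: Carbodiimide-mediated O-acylation of the peroxy acid by the carboxylic acid (standard diacyl peroxide synthesis); any acid 3 left in crude 4 from imidazolide hydrolysis is simply counted into the stoichiometry, and no stereocentre is involved.

**Step 4**
Reactants: 2 3,5-bis(benzyloxy)phenol; 6 acrolein; 5 bis[3,4,5-tris(benzyloxy)benzoyl] peroxide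
Product: 8 (3S)-5,7-bis(benzyloxy)-2-hydroxychroman-3-yl 3,4,5-tris(benzyloxy)benzoate (lactol; both C2 anomers), via 5,7-bis(benzyloxy)chroman-2-ol 7 (not isolated)
Conditions: (S)-2-[diphenyl(trimethylsilyloxy)methyl]pyrrolidine (20 mol %), PhCO2H (20 mol %), toluene, 0 °C, 6 (1.2 equiv, slow addition) then rt; then 5 (1.3 equiv), hydroquinone (10 mol %), THF, 0 °C to rt, one pot
Reagents that add atoms: none
Why: Proposed new method: iminium-type activation of acrolein by the amine gives ortho Friedel–Crafts alkylation of the symmetric phenol and lactol closure to 7 (closest precedent: diarylprolinol-silyl-ether-catalysed phenol/enal Friedel–Crafts–hemiacetalisation), and enamine-type activation of the open-chain aldehyde form of 7 by the same amine, whose diphenyl(silyloxy)methyl group shields one face, lets peroxide 5 deliver the aroyloxy group to the open face and sets C3 as S (closest precedent: amine-catalysed α-benzoyloxylation of aldehydes with dibenzoyl peroxide), after which re-closure to the lactol protects the new centre from enolisation.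

**Step 5**
Reactants: 9 (−)-gallocatechin (2S,3R)
Product: 10 penta-O-benzyl-(−)-gallocatechin: (2S,3R)-5,7-bis(benzyloxy)-2-[3,4,5-tris(benzyloxy)phenyl]chroman-3-ol
Conditions: BnBr (5.3 equiv), K2CO3 (6 equiv), degassed DMF, −10 °C to rt, Ar
Reagents that add atoms: benzyl bromide, BrCc1ccccc1
Why: Williamson etherification of the five phenols; carbonate does not deprotonate the secondary alcohol, and the thermodynamically favoured 2,3-trans ring is not epimerised, so C2 (S) and C3 (R) are carried through unchanged.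

**Step 6**
Reactants: 10 penta-O-benzyl-(−)-gallocatechin; 3 3,4,5-tris(benzyloxy)benzoic acid
Product: 11 octa-O-benzyl-(−)-gallocatechin gallate: (2S,3R)-5,7-bis(benzyloxy)-2-[3,4,5-tris(benzyloxy)phenyl]chroman-3-yl 3,4,5-tris(benzyloxy)benzoate
Conditions: 3 (1.3 equiv), DCC (1.5 equiv), 4-(dimethylamino)pyridine (0.2 equiv), CH2Cl2, rt
Reagents that add atoms: none
Why: Steglich esterification of the C3 alcohol; the C3–O bond is not broken, so C3 stays R and C2 stays S.

**Step 7**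
Reactants: 8 lactol gallate (3S); 11 octa-O-benzyl-(−)-gallocatechin gallate
Product: 13 2,3-trans 2-arylchroman: (2R,3S)-5,7-bis(benzyloxy)-3-[3,4,5-tris(benzyloxy)benzoyloxy]chroman-2-yl unit bonded through C2 to C8 of 11, via cis-fused acyloxonium triflate 12 (not isolated)
Conditions: 11 (2.5 equiv), Me3SiOTf (0.3 equiv), 4 Å molecular sieves, CH2Cl2, −40 °C, 8 added over 2 h; Et3N quench; excess 11 recovered
Reagents that add atoms: none
Why: Lewis-acid-promoted Friedel–Crafts C-arylation of a lactol (C-glycosylation type, as in silyl-triflate-mediated couplings of benzylated flavans), in which the neighbouring 3-O-aroyl group bridges the anomeric cation as the cis-fused acyloxonium ion 12 and the least hindered, most nucleophilic ring A position of 11 (C8) opens it from the opposite face, giving the 2,3-trans (2R) product while slow addition keeps the donor's own ring from competing.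

**Step 8**
Reactants: 14 5-bromobenzene-1,2,3-triol
Product: 15 5-bromo-1,2,3-tris(benzyloxy)benzene
Conditions: BnBr (3.3 equiv), K2CO3 (4 equiv), DMF, rt
Reagents that add atoms: benzyl bromide, BrCc1ccccc1
Why: Williamson etherification of the three phenols; the aryl bromide is inert and no stereocentre is involved.

**Step 9**
Reactants: 13 2,3-trans 2-arylchroman; 15 5-bromo-1,2,3-tris(benzyloxy)benzene
Product: 19 hexadeca-O-benzyl ether of the target (lower unit 2S,3R; propyl chain 1R,2S; one free phenol on the upper phloroglucinol ring), via aryllithium 16 (not isolated), via diarylzinc 17 (not isolated), via trans-acyloxonium zinc phenoxide 18 (not isolated)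
Conditions: 15 (3.0 equiv), n-BuLi (3.0 equiv), toluene/Et2O, −78 °C; ZnBr2 (1.5 equiv), −78 to 0 °C; then 13 (1.0 equiv), ZnBr2 (1.0 equiv), CH2Cl2, 0 °C to rt; H2O quench
Reagents that add atoms: none
Why: Proposed new method: ZnBr2 binds the aryl-ether oxygen of 13, whose benzylic C2–O bond (on a 2,4,6-trialkoxyphenyl carbon) lies antiperiplanar to the equatorial 3-O-aroyl group, so ionisation with anchimeric assistance gives the trans-dioxolanylium ion 18 (first inversion) and the arylzinc then transfers ring B' to the benzylic carbon anti to the acyloxonium oxygen (second inversion), a net retention that fixes the diarylmethine centre as R next to the S carbinol; the closest known reactions are the catalyst-free 1,2-trans C-arylation of 2-O-acyl glycosyl donors by diarylzincs and the acid-induced ring opening of 2-(trialkoxyphenyl) C-glycosides and flavans.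

**Step 10**
Reactants: 19 hexadeca-O-benzyl ether of the target
Product: 20 CNP0155034.3
Conditions: H2 (1 atm), Pd(OH)2/C, THF/MeOH (1:1), rt; filtration under Ar; Sephadex LH-20
Reagents that add atoms: none
Why: Catalytic hydrogenolysis of sixteen benzyl ethers, which leaves the two gallate esters, the flavan ether, the diarylmethine C–C bonds and all four stereocentres untouched.

**Compound list**
1 | phloroglucinol | Oc1cc(O)cc(O)c1 | starting material
2 | 3,5-bis(benzyloxy)phenol | Oc1cc(OCc2ccccc2)cc(OCc2ccccc2)c1 | intermediate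
3 | 3,4,5-tris(benzyloxy)benzoic acid | OC(=O)c1cc(OCc2ccccc2)c(OCc2ccccc2)c(OCc2ccccc2)c1 | starting material
4 | 3,4,5-tris(benzyloxy)peroxybenzoic acid | OOC(=O)c1cc(OCc2ccccc2)c(OCc2ccccc2)c(OCc2ccccc2)c1 | intermediate
5 | bis[3,4,5-tris(benzyloxy)benzoyl] peroxide | O=C(OOC(=O)c1cc(OCc2ccccc2)c(OCc2ccccc2)c(OCc2ccccc2)c1)c1cc(OCc2ccccc2)c(OCc2ccccc2)c(OCc2ccccc2)c1 | intermediate
6 | acrolein (prop-2-enal) | C=CC=O | starting material
7 | 5,7-bis(benzyloxy)chroman-2-ol (racemic lactol) | OC1CCc2c(OCc3ccccc3)cc(OCc3ccccc3)cc2O1 | intermediate (not isolated)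
8 | (3S)-5,7-bis(benzyloxy)-2-hydroxy-3,4-dihydro-2H-chromen-3-yl 3,4,5-tris(benzyloxy)benzoate (both C2 anomers) | OC1Oc2cc(OCc3ccccc3)cc(OCc3ccccc3)c2C[C@@H]1OC(=O)c1cc(OCc2ccccc2)c(OCc2ccccc2)c(OCc2ccccc2)c1 | intermediate
9 | (−)-gallocatechin, (2S,3R)-2-(3,4,5-trihydroxyphenyl)-3,4-dihydro-2H-chromene-3,5,7-triol | O[C@@H]1Cc2c(O)cc(O)cc2O[C@H]1c1cc(O)c(O)c(O)c1 | starting material
10 | (2S,3R)-5,7-bis(benzyloxy)-2-[3,4,5-tris(benzyloxy)phenyl]-3,4-dihydro-2H-chromen-3-ol | O[C@@H]1Cc2c(OCc3ccccc3)cc(OCc3ccccc3)cc2O[C@H]1c1cc(OCc2ccccc2)c(OCc2ccccc2)c(OCc2ccccc2)c1 | intermediate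
11 | (2S,3R)-5,7-bis(benzyloxy)-2-[3,4,5-tris(benzyloxy)phenyl]-3,4-dihydro-2H-chromen-3-yl 3,4,5-tris(benzyloxy)benzoate | O=C(O[C@@H]1Cc2c(OCc3ccccc3)cc(OCc3ccccc3)cc2O[C@H]1c1cc(OCc2ccccc2)c(OCc2ccccc2)c(OCc2ccccc2)c1)c1cc(OCc2ccccc2)c(OCc2ccccc2)c(OCc2ccccc2)c1 | intermediate
12 | cis-fused 2-[3,4,5-tris(benzyloxy)phenyl]-1,3-dioxolan-2-ylium ion across C2–C3 of the 5,7-bis(benzyloxy)chroman (C3 S), triflate | C1[C@@H]2OC(c3cc(OCc4ccccc4)c(OCc4ccccc4)c(OCc4ccccc4)c3)=[O+][C@@H]2Oc2cc(OCc3ccccc3)cc(OCc3ccccc3)c21.[O-]S(=O)(=O)C(F)(F)F | intermediate (not isolated)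
13 | (2R,3S)-5,7-bis(benzyloxy)-2-{(2S,3R)-5,7-bis(benzyloxy)-3-[3,4,5-tris(benzyloxy)benzoyloxy]-2-[3,4,5-tris(benzyloxy)phenyl]-3,4-dihydro-2H-chromen-8-yl}-3,4-dihydro-2H-chromen-3-yl 3,4,5-tris(benzyloxy)benzoate | O=C(O[C@H]1Cc2c(OCc3ccccc3)cc(OCc3ccccc3)cc2O[C@@H]1c1c(OCc2ccccc2)cc(OCc2ccccc2)c2c1O[C@@H](c1cc(OCc3ccccc3)c(OCc3ccccc3)c(OCc3ccccc3)c1)[C@H](OC(=O)c1cc(OCc3ccccc3)c(OCc3ccccc3)c(OCc3ccccc3)c1)C2)c1cc(OCc2ccccc2)c(OCc2ccccc2)c(OCc2ccccc2)c1 | intermediate
14 | 5-bromobenzene-1,2,3-triol | Oc1cc(Br)cc(O)c1O | starting material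
15 | 5-bromo-1,2,3-tris(benzyloxy)benzene | Brc1cc(OCc2ccccc2)c(OCc2ccccc2)c(OCc2ccccc2)c1 | intermediate
16 | [3,4,5-tris(benzyloxy)phenyl]lithium | [Li]c1cc(OCc2ccccc2)c(OCc2ccccc2)c(OCc2ccccc2)c1 | intermediate (not isolated)
17 | bis[3,4,5-tris(benzyloxy)phenyl]zinc | [Zn](c1cc(OCc2ccccc2)c(OCc2ccccc2)c(OCc2ccccc2)c1)c1cc(OCc2ccccc2)c(OCc2ccccc2)c(OCc2ccccc2)c1 | intermediate (not isolated)
18 | (4S,5S)-trans-2-[3,4,5-tris(benzyloxy)phenyl]-1,3-dioxolan-2-ylium ion bearing 4-[2,4-bis(benzyloxy)-6-oxidobenzyl] and 5-(C8 aryl of unit 11); phenoxide zinc-bound, drawn as zwitterion | [O-]c1cc(OCc2ccccc2)cc(OCc2ccccc2)c1C[C@@H]1OC(c2cc(OCc3ccccc3)c(OCc3ccccc3)c(OCc3ccccc3)c2)=[O+][C@H]1c1c(OCc2ccccc2)cc(OCc2ccccc2)c2c1O[C@@H](c1cc(OCc3ccccc3)c(OCc3ccccc3)c(OCc3ccccc3)c1)[C@H](OC(=O)c1cc(OCc3ccccc3)c(OCc3ccccc3)c(OCc3ccccc3)c1)C2 | intermediate (not isolated)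
19 | (2S,3R)-5,7-bis(benzyloxy)-8-{(1R,2S)-3-[2,4-bis(benzyloxy)-6-hydroxyphenyl]-2-[3,4,5-tris(benzyloxy)benzoyloxy]-1-[3,4,5-tris(benzyloxy)phenyl]propyl}-2-[3,4,5-tris(benzyloxy)phenyl]-3,4-dihydro-2H-chromen-3-yl 3,4,5-tris(benzyloxy)benzoate | O=C(O[C@@H](Cc1c(OCc2ccccc2)cc(OCc2ccccc2)cc1O)[C@H](c1cc(OCc2ccccc2)c(OCc2ccccc2)c(OCc2ccccc2)c1)c1c(OCc2ccccc2)cc(OCc2ccccc2)c2c1O[C@@H](c1cc(OCc3ccccc3)c(OCc3ccccc3)c(OCc3ccccc3)c1)[C@H](OC(=O)c1cc(OCc3ccccc3)c(OCc3ccccc3)c(OCc3ccccc3)c1)C2)c1cc(OCc2ccccc2)c(OCc2ccccc2)c(OCc2ccccc2)c1 | intermediate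
20 | (2S,3R)-8-[(1R,2S)-2-(3,4,5-trihydroxybenzoyloxy)-3-(2,4,6-trihydroxyphenyl)-1-(3,4,5-trihydroxyphenyl)propyl]-5,7-dihydroxy-2-(3,4,5-trihydroxyphenyl)-3,4-dihydro-2H-chromen-3-yl 3,4,5-trihydroxybenzoate (CNP0155034.3) | O=C(O[C@@H](Cc1c(O)cc(O)cc1O)[C@H](c1cc(O)c(O)c(O)c1)c1c(O)cc(O)c2c1O[C@@H](c1cc(O)c(O)c(O)c1)[C@H](OC(=O)c1cc(O)c(O)c(O)c1)C2)c1cc(O)c(O)c(O)c1 | target

**Count and risks**
Total: 10 steps. Longest linear sequence: 6 steps (2 → 3 → 4 → 7 → 9 → 10).

Stereochemical bookkeeping: the lower C2 (S) and C3 (R) come from 9 and are not touched in steps 5 and 6. The carbinol centre (S) is set in step 4, expected at roughly 90% ee by analogy with α-benzoyloxylation. Because 11 is enantiopure, the minor enantiomer of 8 becomes a diastereomer of 13 and is removed by chromatography; 13 enters step 9 as the single 2,3-trans isomer. The diarylmethine centre (R) is relayed from the carbinol in step 9.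

The three steps most likely to fail are 4, 7 and 9.

Step 4 (one-pot annulation/α-aroyloxylation; the electron-rich peroxide may be sluggish or attack the catalyst). The fallback sets out from 2 and 6. Lactol 7 is isolated from the same amine-catalysed annulation run without peroxide. It is then oxygenated with nitrosobenzene under D-proline catalysis (DMSO, rt) to (3S)-3-(anilinooxy)-5,7-bis(benzyloxy)chroman-2-ol F1. The N–O bond is cleaved with Zn/AcOH to (3S)-5,7-bis(benzyloxy)chroman-2,3-diol F2. Both hydroxyls are esterified with acid 3 (EDC·HCl, 4-(dimethylamino)pyridine, CH2Cl2) to (3S)-5,7-bis(benzyloxy)chroman-2,3-diyl bis[3,4,5-tris(benzyloxy)benzoate] F3. F3 is an anomeric-ester donor; coupling it with 11 (BF3·OEt2, CH2Cl2, −40 °C) brings the route back at 13.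

Step 7 (Friedel–Crafts C-arylation; the donor's own ring A' can self-condense, and 13 can over-react with more donor). The fallback sets out from 8 and blocks the donor instead of using excess acceptor. N-Bromosuccinimide (2.1 equiv, CH2Cl2, −20 °C) gives the 6,8-dibromo lactol F4. Coupling F4 with 11 (1.2 equiv, Me3SiOTf) gives the dibromo 2-arylchroman F5. Ring opening of F5 with diarylzinc 17 under the step 9 conditions gives the dibromo hexadeca-O-benzyl compound F6. Hydrogenolysis of F6 (H2, Pd(OH)2/C, Et3N, THF/MeOH) removes bromine and benzyl groups together and comes back to the route at 20.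

Step 9 (ring-opening arylation; ZnBr2 may ionise the ether too slowly, or the arylzinc may attack the acyloxonium carbon). The fallback sets out from 15 and 13 and replaces the zinc reagent and external Lewis acid by a boron-ate aryl transfer. Bromide 15 is converted (n-BuLi, B(OMe)3, −78 °C; then aq. KHF2) into potassium trifluoro[3,4,5-tris(benzyloxy)phenyl]borate F7. With BF3·OEt2 in CH2Cl2/MeCN at −20 °C, F7 gives the aryldifluoroborane, which is itself the Lewis acid that opens the benzylic ether of 13. The aryl group then migrates from the phenoxide-bound borate to the acyloxonium-bridged cation, with the same neighbouring-group control, and the route is rejoined at 19.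

**Further compounds**
F1 | step 4 | (3S)-3-(anilinooxy)-5,7-bis(benzyloxy)chroman-2-ol | OC1Oc2cc(OCc3ccccc3)cc(OCc3ccccc3)c2C[C@@H]1ONc1ccccc1
F2 | step 4 | (3S)-5,7-bis(benzyloxy)chroman-2,3-diol | OC1Oc2cc(OCc3ccccc3)cc(OCc3ccccc3)c2C[C@@H]1O
F3 | step 4 | (3S)-5,7-bis(benzyloxy)chroman-2,3-diyl bis[3,4,5-tris(benzyloxy)benzoate] | O=C(OC1Oc2cc(OCc3ccccc3)cc(OCc3ccccc3)c2C[C@@H]1OC(=O)c1cc(OCc2ccccc2)c(OCc2ccccc2)c(OCc2ccccc2)c1)c1cc(OCc2ccccc2)c(OCc2ccccc2)c(OCc2ccccc2)c1
F4 | step 7 | (3S)-5,7-bis(benzyloxy)-6,8-dibromo-2-hydroxychroman-3-yl 3,4,5-tris(benzyloxy)benzoate | OC1Oc2c(Br)c(OCc3ccccc3)c(Br)c(OCc3ccccc3)c2C[C@@H]1OC(=O)c1cc(OCc2ccccc2)c(OCc2ccccc2)c(OCc2ccccc2)c1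
F5 | step 7 | 6,8-dibromo analogue of 13 (bromines on the upper chroman ring A') | O=C(O[C@H]1Cc2c(OCc3ccccc3)c(Br)c(OCc3ccccc3)c(Br)c2O[C@@H]1c1c(OCc2ccccc2)cc(OCc2ccccc2)c2c1O[C@@H](c1cc(OCc3ccccc3)c(OCc3ccccc3)c(OCc3ccccc3)c1)[C@H](OC(=O)c1cc(OCc3ccccc3)c(OCc3ccccc3)c(OCc3ccccc3)c1)C2)c1cc(OCc2ccccc2)c(OCc2ccccc2)c(OCc2ccccc2)c1
F6 | step 7 | dibromo analogue of 19 (3,5-dibromo-2,4-bis(benzyloxy)-6-hydroxybenzyl end) | O=C(O[C@@H](Cc1c(OCc2ccccc2)c(Br)c(OCc2ccccc2)c(Br)c1O)[C@H](c1cc(OCc2ccccc2)c(OCc2ccccc2)c(OCc2ccccc2)c1)c1c(OCc2ccccc2)cc(OCc2ccccc2)c2c1O[C@@H](c1cc(OCc3ccccc3)c(OCc3ccccc3)c(OCc3ccccc3)c1)[C@H](OC(=O)c1cc(OCc3ccccc3)c(OCc3ccccc3)c(OCc3ccccc3)c1)C2)c1cc(OCc2ccccc2)c(OCc2ccccc2)c(OCc2ccccc2)c1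
F7 | step 9 | potassium trifluoro[3,4,5-tris(benzyloxy)phenyl]borate | [K+].F[B-](F)(F)c1cc(OCc2ccccc2)c(OCc2ccccc2)c(OCc2ccccc2)c1
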